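## Analysis of the target

Target 14 is a depside, an aryl ester that joins two molecules of 2,4-dihydroxy-6-(2-oxoheptyl)benzoic acid, and it has no stereocentre. Ring A is the acyl half and keeps both phenols free, whereas ring B keeps the free carboxyl and the 2-OH and carries the ring A acyl group on its 4-OH. Each ring holds a ketone two atoms from the arene and ortho to a carboxyl carbon, and such keto acids close to six-membered enol lactones (isocoumarins) under acid or on carboxyl activation. The free β-resorcylic acid can also lose CO2 on heating, and the depside ester, which joins a di-ortho-substituted acid to a phenol, is slow to form and easy to cleave. The two halves share one skeleton but need opposite protection: one has to be a carboxyl donor with capped phenols, the other a 4-OH acceptor with a capped carboxyl. The strategy rests on the polyketide pattern of each ring, with the carboxyl on C1, oxygens on C2 and C4 and the 2-oxoheptyl chain on C6. This is the pattern left when C2 of a 3,5,7,9-tetraoxotetradecanoic acid adds to its C7 ketone and C9 survives as the side-chain ketone, so one ring synthesis serves both halves.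

## Retrosynthetic reasoning

14 to 13. The last operation removes three benzyl groups (two ether C–O bonds on ring A, one ester C–O bond on ring B) by hydrogenolysis. It is placed last because it is neutral, so the keto acid that tends towards the enol lactone appears only at the end and never meets acid or an activating agent.

13 to 12. Both ketones are traced back to dioxolanes. The masks have to be present while the depside bond is made and have to come off while the ring B carboxyl is still a benzyl ester, which is why unmasking precedes hydrogenolysis.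

12 to 11 and 9. The depside C(=O)–O bond is cut. This is the only disconnection that divides the molecule into two pieces of identical carbon skeleton. The forward esterification has to pick the 4-OH of 9 over its 2-OH; the hydrogen bond from the 2-OH to the ester carbonyl and the crowding there should decide this.

11 to 10 to 8, and 9 to 8. Both halves come from acid 8 by protecting-group steps. Exhaustive benzylation and ester cleavage give the carboxyl donor 11; benzylation of the carboxylate alone gives the acceptor 9. Nothing is gained by making the halves separately, since 8 already carries the masked ketone both need.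

8 to 6 by way of 7. The ring C1–C6 bond of 8 is cut in the aldol sense. This opens the benzene ring to the triketo carboxylate 7, which is stored as the 4-hydroxypyranone 6, its stable lactone. The cut is made here because one C–C bond then creates the whole substitution pattern. The forward reaction must open the lactone, close C2 onto C7 and aromatise.

6 to 4 and 3. The bond between the exocyclic CH2 of the pyranone and the side-chain ketone carbon is cut. In the forward direction the lateral dianion 5 of the commercial pyranone 4 is acylated by ester 3.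

3 to 1 and 2. The dioxolane is taken back to the ketone of β-keto ester 1 and diol 2. Ketalising first removes the acidic 1,3-dicarbonyl CH2, which would otherwise quench 5, and installs the mask that lasts to step 8.

## Alternatives that were turned down

Alternative 1: Each ring with its oxoheptyl chain is traced back to a pentyl-substituted enol lactone, which is cut at the arene C–H bond and the lactone C–O bond. In the forward key step 2,4-bis(benzyloxy)benzoic acid A1 and dimethylsulfoxonium 2-oxoheptylide A2 react under [Cp*RhCl2]2, AgSbF6 and NaOAc. Carboxylate-directed ortho-rhodation by trivalent rhodium, carbene transfer from the ylide A2 and cyclocondensation give 6,8-bis(benzyloxy)-3-pentyl-1H-isochromen-1-one A3.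
- For: the arene is bought, and only one ortho C–H is open in A1, so regiochemistry is fixed. The carbon skeleton is reached in fewer steps than by the chosen route, and no polyketone has to fold correctly. On these points it is the stronger plan.
- Against: A3 is the enol lactone the target must avoid. It would have to be opened to the keto carboxylate and the ketone masked before any esterification, yet acid-catalysed ketalisation of that keto acid drives it back to A3. The detour through opening and masking costs the steps saved, and a precious metal and a silver salt are needed.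
- Comparison: the chosen route delivers the ketone already masked in 8, and that is what the depside coupling requires.

Alternative 2: Both benzylic CH2–C(=O) bonds are cut on the finished, protected depside. In the forward key step benzyl 2-(benzyloxy)-4-{[2,4-bis(benzyloxy)-6-(chloromethyl)benzoyl]oxy}-6-(chloromethyl)benzoate A4 and two molecules of hexanoyl chloride A5 are coupled with NiCl2, a bipyridine ligand and Mn powder. The product is benzyl 2-(benzyloxy)-4-{[2,4-bis(benzyloxy)-6-(2-oxoheptyl)benzoyl]oxy}-6-(2-oxoheptyl)benzoate A6.
- For: it is the most convergent plan. The ketones of A6 arrive at the right oxidation level with no mask, and the depside is assembled from simple orsellinate-type units; in step economy after the depside it is stronger.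
- Against: two couplings with A5 must succeed in one molecule at di-ortho-substituted benzylic carbons, where benzyl radicals like to dimerise. A chloromethyl group ortho to an ester closes readily to a phthalide, and more so next to the activated aryl ester of ring A. Zerovalent nickel can insert into the aryl ester C–O bond. A4 itself needs benzylic chlorination of two electron-rich rings.
- Comparison: the chosen route is longer but never places a reactive benzylic halide beside an ester, because each side chain is already in place when its ring forms.

Alternative 3: Ring bonds C1–C2 and C5–C6 of the benzoate are cut in a [4+2] sense. In the forward key step 1-methoxy-1,3-bis(trimethylsilyloxy)buta-1,3-diene A7 and benzyl 4-(2-pentyl-1,3-dioxolan-2-yl)but-2-ynoate A8 are heated. The adduct aromatises by loss of its methoxy group and is desilylated to benzyl 2,4-dihydroxy-6-[(2-pentyl-1,3-dioxolan-2-yl)methyl]benzoate A9, which is the same compound as 9.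
- For: the polarity of diene and ynoate fixes the regiochemistry, there is no competing cyclisation mode, and the acceptor half A9 arrives in one step. On regiocontrol it is stronger than an aldol fold.
- Against: A8 has to be built around a CH2 lying between an alkyne and a ketal carbon, whose ketone precursors isomerise easily to allenyl ketones. A β-alkyl ynoate is a sluggish dienophile and needs heat that the labile diene A7 tolerates poorly. The dioxolane and silyl enol ethers rule out Lewis acid help. The donor half would still need benzylation and ester cleavage.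
- Comparison: the chosen route gets the same ring from two commodity compounds in a water-tolerant medium and gives the free acid 8, which divides into both halves.

Key step: step 3

Remark: the target has no stereocentre, so nothing has to be set or protected in that respect. Benzyl bromide, bases and coupling agents are treated as reagents and carry no compound number.

## Route

Step 1
Reactants: 1 methyl 3-oxooctanoate; 2 ethylene glycol
Product: 3 methyl (2-pentyl-1,3-dioxolan-2-yl)acetate
Conditions: 2 (3 equiv), p-TsOH·H2O (0.05 equiv), toluene, Dean–Stark, reflux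
Reagents that add atoms: none
Why: Acid-catalysed ketalisation of the ketone of a β-keto ester with azeotropic removal of water; the ester carbonyl does not ketalise, and the dioxolane removes the acidic 1,3-dicarbonyl CH2 that would quench the carbanion of step 2.

Step 2
Reactants: 4 4-hydroxy-6-methyl-2H-pyran-2-one; 3 methyl (2-pentyl-1,3-dioxolan-2-yl)acetate
Product: 6 4-hydroxy-6-[2-oxo-3-(2-pentyl-1,3-dioxolan-2-yl)propyl]-2H-pyran-2-one, via dilithiated 4-hydroxy-6-methylpyran-2-one 5 (not isolated)
Conditions: 4 (2.3 equiv), LiN(i-Pr)2 (4.5 equiv), THF/DMPU, −78 → −20 °C; then 3 (1 equiv), −78 → 0 °C; AcOH, then pH 4 buffer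
Reagents that add atoms: none
Why: Lateral dianion formation at the 6-methyl group of the hydroxypyranone and Claisen-type C-acylation by an ester, a known entry to 6-(2-oxoalkyl)-4-hydroxypyranones. Two equivalents of 5 are used because the product is deprotonated at its new doubly activated CH2. The amide base is kept just short of two per pyranone so that no free amide enolises 3 and opens its dioxolane by β-elimination.

Step 3
Reactants: 6 4-hydroxy-6-[2-oxo-3-(2-pentyl-1,3-dioxolan-2-yl)propyl]-2H-pyran-2-one
Product: 8 2,4-dihydroxy-6-[(2-pentyl-1,3-dioxolan-2-yl)methyl]benzoic acid, via ring-opened triketo carboxylate 7 (not isolated)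
Conditions: KOH (about 2 M, excess), MeOH/H2O 9:1, 23 °C; then 1 M HCl to pH 3 at 0 °C, immediate extraction
Reagents that add atoms: potassium hydroxide, [K+].[OH-]
Why: Hydroxide adds to the lactone carbonyl of 6 and the ring oxygen leaves as an enolate, which unrolls the pyranone into the 3,5,7-triketo carboxylate 7 (numbered from the carboxylate carbon, dioxolane at C9). The doubly activated C2, flanked by the carboxylate and the C3 ketone, is the best-stabilised carbanion of the chain and adds to the C7 carbonyl, making the C2–C7 bond that becomes the C1–C6 bond of the arene. The ring closes in a 6-(enolendo)-exo-trig aldol mode, which the Baldwin rules for enolates allow. Loss of the C7 hydroxyl as water and enolisation of the C3 and C5 carbonyls then give the benzene ring irreversibly, with OH on C2 and C4 and the masked side chain on C6, and no stereocentre is formed. The closest known reaction type is the base-induced conversion of 6-(2-oxoalkyl)-4-hydroxypyran-2-ones and of free 3,5,7-triketo acids into orsellinic-type acids. The step needs the C2-to-C7 aldol to win over a C6-to-C1 Claisen closure and over a C8-to-C3 aldol: the first is excluded because C1 is a carboxylate and no longer an electrophile, the second is disfavoured because C8 is activated by one carbonyl only and sits beside the quaternary dioxolane carbon. Opening of the dioxolane by β-elimination from a C8 carbanion is reversible, since the tethered alkoxide can add back, whereas aromatisation is not, so the material should still drain to 8.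

Step 4
Reactants: 8 2,4-dihydroxy-6-[(2-pentyl-1,3-dioxolan-2-yl)methyl]benzoic acid
Product: 9 benzyl 2,4-dihydroxy-6-[(2-pentyl-1,3-dioxolan-2-yl)methyl]benzoate
Conditions: BnBr (1.05 equiv), KHCO3 (1.2 equiv), DMF, 23 °C
Reagents that add atoms: benzyl bromide, BrCc1ccccc1
Why: SN2 alkylation of the carboxylate; KHCO3 deprotonates the carboxylic acid but not the phenols, so only the ester forms, and room temperature avoids decarboxylation of the β-resorcylic acid.

Step 5
Reactants: 8 2,4-dihydroxy-6-[(2-pentyl-1,3-dioxolan-2-yl)methyl]benzoic acid
Product: 10 benzyl 2,4-bis(benzyloxy)-6-[(2-pentyl-1,3-dioxolan-2-yl)methyl]benzoate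
Conditions: BnBr (3.5 equiv), K2CO3 (4 equiv), DMF, 60 °C
Reagents that add atoms: benzyl bromide, BrCc1ccccc1
Why: Williamson etherification of both phenols together with carboxylate alkylation; the warm DMF is needed for the hydrogen-bonded 2-OH, and the dioxolane is inert to carbonate.

Step 6
Reactants: 10 benzyl 2,4-bis(benzyloxy)-6-[(2-pentyl-1,3-dioxolan-2-yl)methyl]benzoate
Product: 11 2,4-bis(benzyloxy)-6-[(2-pentyl-1,3-dioxolan-2-yl)methyl]benzoic acid
Conditions: KOH (5 equiv), DMSO/H2O 4:1, 80 °C; then 1 M HCl to pH 3 at 0 °C
Reagents that add atoms: potassium hydroxide, [K+].[OH-]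
Why: Saponification by acyl substitution at a di-ortho-substituted benzoate, for which poorly solvated hydroxide in aqueous DMSO is the usual remedy; benzyl ethers and the dioxolane are stable to base, and the acid is set free cold and briefly to spare the ketal.

Step 7
Reactants: 11 2,4-bis(benzyloxy)-6-[(2-pentyl-1,3-dioxolan-2-yl)methyl]benzoic acid; 9 benzyl 2,4-dihydroxy-6-[(2-pentyl-1,3-dioxolan-2-yl)methyl]benzoate
Product: 12 benzyl 4-({2,4-bis(benzyloxy)-6-[(2-pentyl-1,3-dioxolan-2-yl)methyl]benzoyl}oxy)-2-hydroxy-6-[(2-pentyl-1,3-dioxolan-2-yl)methyl]benzoate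
Conditions: DCC (1.2 equiv), DMAP (0.2 equiv), CH2Cl2, 0 → 23 °C
Reagents that add atoms: none
Why: Steglich esterification; the 4-OH of 9 is the more acidic and unhindered phenol, while the 2-OH is held in a hydrogen bond to the ester carbonyl, so acylation should go to O4. The dioxolane of 11 keeps the activated carboxyl from being trapped by a ketone enol as an enol lactone.

Step 8
Reactants: 12 benzyl 4-({2,4-bis(benzyloxy)-6-[(2-pentyl-1,3-dioxolan-2-yl)methyl]benzoyl}oxy)-2-hydroxy-6-[(2-pentyl-1,3-dioxolan-2-yl)methyl]benzoate
Product: 13 benzyl 4-{[2,4-bis(benzyloxy)-6-(2-oxoheptyl)benzoyl]oxy}-2-hydroxy-6-(2-oxoheptyl)benzoate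
Conditions: 1 M aq. HCl/THF 1:4, 23 °C
Reagents that add atoms: water, O
Why: Acid-catalysed hydrolysis of both dioxolanes through oxocarbenium ions; benzyl ethers, the benzyl ester and the aryl ester tolerate dilute aqueous acid at room temperature, and without heat or a free carboxyl the enol lactonisation should not compete.

Step 9
Reactants: 13 benzyl 4-{[2,4-bis(benzyloxy)-6-(2-oxoheptyl)benzoyl]oxy}-2-hydroxy-6-(2-oxoheptyl)benzoate
Product: 14 4-{[2,4-dihydroxy-6-(2-oxoheptyl)benzoyl]oxy}-2-hydroxy-6-(2-oxoheptyl)benzoic acid
Conditions: H2 (1 atm), Pd/C (10% Pd), EtOAc, 23 °C; filtration and evaporation without heating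
Reagents that add atoms: none
Why: Hydrogenolysis of two benzyl ethers and one benzyl ester under neutral conditions; dialkyl ketones and the aryl ester are not reduced at this pressure, and the neutral, cold work-up keeps the keto acid open.

## Compound list

1 | methyl 3-oxooctanoate | CCCCCC(=O)CC(=O)OC | starting material
2 | ethylene glycol | OCCO | starting material
3 | methyl (2-pentyl-1,3-dioxolan-2-yl)acetate | CCCCCC1(CC(=O)OC)OCCO1 | intermediate
4 | 4-hydroxy-6-methyl-2H-pyran-2-one | Cc1cc(O)cc(=O)o1 | starting material
5 | dilithiated 4-hydroxy-6-methylpyran-2-one | [Li+].[Li+].[CH2-]C1=CC([O-])=CC(=O)O1 | intermediate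
6 | 4-hydroxy-6-[2-oxo-3-(2-pentyl-1,3-dioxolan-2-yl)propyl]-2H-pyran-2-one | CCCCCC1(CC(=O)CC2=CC(O)=CC(=O)O2)OCCO1 | intermediate
7 | potassium 3,5,7-trioxo-8-(2-pentyl-1,3-dioxolan-2-yl)octanoate | CCCCCC1(CC(=O)CC(=O)CC(=O)CC(=O)[O-])OCCO1.[K+] | intermediate
8 | 2,4-dihydroxy-6-[(2-pentyl-1,3-dioxolan-2-yl)methyl]benzoic acid | CCCCCC1(Cc2cc(O)cc(O)c2C(=O)O)OCCO1 | intermediate
9 | benzyl 2,4-dihydroxy-6-[(2-pentyl-1,3-dioxolan-2-yl)methyl]benzoate | CCCCCC1(Cc2cc(O)cc(O)c2C(=O)OCc2ccccc2)OCCO1 | intermediate
10 | benzyl 2,4-bis(benzyloxy)-6-[(2-pentyl-1,3-dioxolan-2-yl)methyl]benzoate | CCCCCC1(Cc2cc(OCc3ccccc3)cc(OCc3ccccc3)c2C(=O)OCc2ccccc2)OCCO1 | intermediate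
11 | 2,4-bis(benzyloxy)-6-[(2-pentyl-1,3-dioxolan-2-yl)methyl]benzoic acid | CCCCCC1(Cc2cc(OCc3ccccc3)cc(OCc3ccccc3)c2C(=O)O)OCCO1 | intermediate
12 | benzyl 4-({2,4-bis(benzyloxy)-6-[(2-pentyl-1,3-dioxolan-2-yl)methyl]benzoyl}oxy)-2-hydroxy-6-[(2-pentyl-1,3-dioxolan-2-yl)methyl]benzoate | CCCCCC1(Cc2cc(OCc3ccccc3)cc(OCc3ccccc3)c2C(=O)Oc2cc(O)c(C(=O)OCc3ccccc3)c(CC3(CCCCC)OCCO3)c2)OCCO1 | intermediate
13 | benzyl 4-{[2,4-bis(benzyloxy)-6-(2-oxoheptyl)benzoyl]oxy}-2-hydroxy-6-(2-oxoheptyl)benzoate | CCCCCC(=O)Cc1cc(OCc2ccccc2)cc(OCc2ccccc2)c1C(=O)Oc1cc(O)c(C(=O)OCc2ccccc2)c(CC(=O)CCCCC)c1 | intermediate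
14 | 4-{[2,4-dihydroxy-6-(2-oxoheptyl)benzoyl]oxy}-2-hydroxy-6-(2-oxoheptyl)benzoic acid | CCCCCC(=O)Cc1cc(OC(=O)c2c(O)cc(O)cc2CC(=O)CCCCC)cc(O)c1C(=O)O | target

## Step count and weak points

Total: 9 steps. Longest linear sequence: 8 steps (1, 2, 3, 5, 6, 7, 8, 9); step 4 is a one-step branch from 8.

Step 3 (key step). The most likely failures are retro-Claisen cleavage of the polyketone chain by hydroxide or methoxide before the aldol closes, return of unreacted 7 to pyranone 6 on acidification, and hydrolysis of the dioxolane or loss of CO2 during the acidic work-up, since the free carboxyl of 8 sits next to the ketal. The fallback sets out from 3 and comes back at 9. Ester 3 is converted with MeNHOMe·HCl and i-PrMgCl into N-methoxy-N-methyl-2-(2-pentyl-1,3-dioxolan-2-yl)acetamide F1. The dianion of the known 2,2-dimethyl-6-(2-oxopropyl)-4H-1,3-dioxin-4-one F2, formed with 2 equiv LiN(i-Pr)2, is acylated at its terminal methyl by F1 and gives 6-[2,4-dioxo-5-(2-pentyl-1,3-dioxolan-2-yl)pentyl]-2,2-dimethyl-4H-1,3-dioxin-4-one F3. Heating F3 in toluene with benzyl alcohol releases acetone by retro-[4+2], and the acylketene is trapped as benzyl 3,5,7-trioxo-8-(2-pentyl-1,3-dioxolan-2-yl)octanoate F4. Mild base (Et3N, then Cs2CO3) brings about the same C2-to-C7 aldol and aromatisation on F4, now without hydroxide, and gives 9 directly. Compound 10 is then made from 9 instead of from 8 with benzyl bromide and K2CO3, and the route continues at step 6.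

Step 2. Proton transfer from the α-CH2 of ester 3 to the dianion can compete with acylation, after which the ester enolate opens its dioxolane by β-elimination; conversion also stalls if the product consumes more of 5 than allowed for. The fallback sets out from 3 and returns at 6, replacing the Claisen acylation by an aldol addition and an oxidation. Ester 3 is reduced with i-Bu2AlH at −78 °C to (2-pentyl-1,3-dioxolan-2-yl)acetaldehyde F5. Dianion 5 adds to F5 at −78 °C, much faster than it can enolise it, and gives racemic 4-hydroxy-6-[2-hydroxy-3-(2-pentyl-1,3-dioxolan-2-yl)propyl]-2H-pyran-2-one F6. Oxidation of the secondary alcohol of F6 with IBX in DMSO gives 6.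

Step 7. Acyl transfer from the crowded O-acylisourea of a di-ortho-substituted acid may be slow, so rearrangement to the N-acylurea could take over, and some acylation at O2 or double acylation may appear. The fallback sets out from 11 and returns at 12, with a small, neutral, isolable acyl donor. Acid 11 is converted with cyanuric fluoride and pyridine into 2,4-bis(benzyloxy)-6-[(2-pentyl-1,3-dioxolan-2-yl)methyl]benzoyl fluoride F7. F7 is then combined with the 4-phenoxide of 9, formed with K2CO3 in MeCN, where the more acidic 4-OH is the one deprotonated, and gives 12.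

Step 6. Acyl substitution at the shielded carbonyl may stop short, and forcing it with heat invites loss of CO2 from the product. The fallback sets out from 8 and returns at 11 without any attack at the carbonyl. Acid 8 is esterified with allyl bromide and KHCO3 to prop-2-en-1-yl 2,4-dihydroxy-6-[(2-pentyl-1,3-dioxolan-2-yl)methyl]benzoate F8. Benzylation of F8 with benzyl bromide and K2CO3 gives prop-2-en-1-yl 2,4-bis(benzyloxy)-6-[(2-pentyl-1,3-dioxolan-2-yl)methyl]benzoate F9. Pd(PPh3)4 (zerovalent palladium) with morpholine removes the allyl group of F9 through the π-allyl complex and gives 11.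

## Further compounds

F1 | step 3 | N-methoxy-N-methyl-2-(2-pentyl-1,3-dioxolan-2-yl)acetamide | CCCCCC1(CC(=O)N(C)OC)OCCO1
F2 | step 3 | 2,2-dimethyl-6-(2-oxopropyl)-4H-1,3-dioxin-4-one | CC(=O)CC1=CC(=O)OC(C)(C)O1
F3 | step 3 | 6-[2,4-dioxo-5-(2-pentyl-1,3-dioxolan-2-yl)pentyl]-2,2-dimethyl-4H-1,3-dioxin-4-one | CCCCCC1(CC(=O)CC(=O)CC2=CC(=O)OC(C)(C)O2)OCCO1
F4 | step 3 | benzyl 3,5,7-trioxo-8-(2-pentyl-1,3-dioxolan-2-yl)octanoate | CCCCCC1(CC(=O)CC(=O)CC(=O)CC(=O)OCc2ccccc2)OCCO1
F5 | step 2 | (2-pentyl-1,3-dioxolan-2-yl)acetaldehyde | CCCCCC1(CC=O)OCCO1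
F6 | step 2 | 4-hydroxy-6-[2-hydroxy-3-(2-pentyl-1,3-dioxolan-2-yl)propyl]-2H-pyran-2-one (racemic) | CCCCCC1(CC(O)CC2=CC(O)=CC(=O)O2)OCCO1
F7 | step 7 | 2,4-bis(benzyloxy)-6-[(2-pentyl-1,3-dioxolan-2-yl)methyl]benzoyl fluoride | CCCCCC1(Cc2cc(OCc3ccccc3)cc(OCc3ccccc3)c2C(F)=O)OCCO1
F8 | step 6 | prop-2-en-1-yl 2,4-dihydroxy-6-[(2-pentyl-1,3-dioxolan-2-yl)methyl]benzoate | CCCCCC1(Cc2cc(O)cc(O)c2C(=O)OCC=C)OCCO1
F9 | step 6 | prop-2-en-1-yl 2,4-bis(benzyloxy)-6-[(2-pentyl-1,3-dioxolan-2-yl)methyl]benzoate | CCCCCC1(Cc2cc(OCc3ccccc3)cc(OCc3ccccc3)c2C(=O)OCC=C)OCCO1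
A1 | alternative 1 | 2,4-bis(benzyloxy)benzoic acid | OC(=O)c1ccc(OCc2ccccc2)cc1OCc1ccccc1
A2 | alternative 1 | dimethylsulfoxonium 2-oxoheptylide | CCCCCC(=O)C=S(C)(C)=O
A3 | alternative 1 | 6,8-bis(benzyloxy)-3-pentyl-1H-isochromen-1-one | CCCCCC1=Cc2cc(OCc3ccccc3)cc(OCc3ccccc3)c2C(=O)O1
A4 | alternative 2 | benzyl 2-(benzyloxy)-4-{[2,4-bis(benzyloxy)-6-(chloromethyl)benzoyl]oxy}-6-(chloromethyl)benzoate | ClCc1cc(OCc2ccccc2)cc(OCc2ccccc2)c1C(=O)Oc1cc(CCl)c(C(=O)OCc2ccccc2)c(OCc2ccccc2)c1
A5 | alternative 2 | hexanoyl chloride | CCCCCC(Cl)=O
A6 | alternative 2 | benzyl 2-(benzyloxy)-4-{[2,4-bis(benzyloxy)-6-(2-oxoheptyl)benzoyl]oxy}-6-(2-oxoheptyl)benzoate | CCCCCC(=O)Cc1cc(OCc2ccccc2)cc(OCc2ccccc2)c1C(=O)Oc1cc(CC(=O)CCCCC)c(C(=O)OCc2ccccc2)c(OCc2ccccc2)c1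
A7 | alternative 3 | 1-methoxy-1,3-bis(trimethylsilyloxy)buta-1,3-diene | COC(O[Si](C)(C)C)=CC(=C)O[Si](C)(C)C
A8 | alternative 3 | benzyl 4-(2-pentyl-1,3-dioxolan-2-yl)but-2-ynoate | CCCCCC1(CC#CC(=O)OCc2ccccc2)OCCO1
A9 | alternative 3 | benzyl 2,4-dihydroxy-6-[(2-pentyl-1,3-dioxolan-2-yl)methyl]benzoate | CCCCCC1(Cc2cc(O)cc(O)c2C(=O)OCc2ccccc2)OCCO1
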